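G and L make G.L in four vessels, and I want the one that ends with the most of it.

    G ⇌ D (K1 = 3.0, k1 = 0.0101 min⁻¹)
    G + L ⇌ G.L (K2 = 27.0 M⁻¹, k2 = 0.155 M⁻¹ min⁻¹)
    L + D → L.D (k3 = 0.228 M⁻¹ min⁻¹)
    L ⇌ X (K4 = 0.733, k4 = 0.0137 min⁻¹)

| setting | dusk | summer | dawn | noon |
|---|---|---|---|---|
| G | 0.25 M | 0.25 M | 0.25 M (fed, over 32.0 min) | 0.25 M |
| L | 0.800 equiv | 0.800 equiv | 0.800 equiv | 0.800 equiv (fed, over 32.0 min) |
| time | 40 min |  | 40 min | 40 min |
| remark | a closed flask charged with all of it at once and left for 40 min | a single well-mixed tank run continuously and read at steady state, 40 min in it on average | all but G at the start; G goes in evenly over 32.0 min, the run ends at 40 min | all but L at the start; L goes in evenly over 32.0 min, the run ends at 40 min |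

* the set-up with the highest amount of G.L at the outlet or at the end, in percent of the G put in ("none" if the first two lie within 2 percentage points) (dusk / summer / dawn / noon / none)
* amount of G.L at the outlet or at the end, in percent of the G put in, dusk
* amount of G.L at the outlet or at the end, in percent of the G put in, summer
* amount of G.L at the outlet or at the end, in percent of the G put in, dawn
* amount of G.L at the outlet or at the end, in percent of the G put in, noon

- the stated concentrations are those of everything mixed, before any reaction; amounts are the same in each set-up
- the feed brings no volume worth counting
- run time (dusk): 40 min

L, at 0.800 equiv, is the limiting reagent. I start with dusk, where the rate of step 2 is its forward constant times c(G) times c(L). I treat G's leak by step one and L's leak by step 4 as plain first-order losses, together 0.0238 min⁻¹. The product of c(G) and c(L) then carries exp(−st), and integrating that factor over the run shrinks the clock to a contact time 25.8 min, the stretch of undiminished charges that gives the same contact. Put into the integrated second-order law with r the equivalents of L, it gives E = exp(k c(G) (1 − r) × contact time) = 1.22, and the yield is r(E − 1)/(E − r).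

Which numbers must be good? Halving the forward constant of step 2 costs 14 percentage points. Doubling the constant of step 4 costs 4.8 points, and doubling that of step one costs 3.6 points. I leave step 3 out of the integral to keep it closed, although step one forms D during the run and step 3 then consumes L, so this omission puts my number on the high side. I also drop the back steps, though L and X relax with a half-life of 21.4 min, shorter than the run, so that leak slows in dusk. My number for dusk is 42.0%. Evenly dosed material stays 24.0 min on average, less than dusk's 40 min, and the tank reacts at outlet concentrations, so I pick dusk.

The forecast says dusk, with 35%, 24.5%, 26.5% and 21% for dusk, summer, dawn and noon, on the ground that “having both concentrated from the start (dusk) wins”. The simulation gives dusk, with 35.8%, 24.4%, 27.0% and 26.0% in that order.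

Dusk stands at 0.851 of my number. At 8.28 min in dusk, L has a half-life of 24 min by the forward rate of step 2, shorter than the 69 min of G by the forward rate of step one. In the neighbour of dusk charged with 0.062 M of G, the contact time stays 25.8 min, the law gives 16.2%, and dusk's ratio turns that into 13.8%. The computed flask gives 14.5%.

The constants are those of an exercise; the run is a simulation.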